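The leftover I hand over with this flask is a gap: in each earlier run, free monomer plus monomer in chains falls short of the charge, on average by 4.22% in north, 6.82% in north-east and 4.38% in south-west. I read it as free monomer lost to the protic impurity, one for each impurity, so the impurity is the limiting reagent of this loss, with 8.00 mM against 0.16 M. For this flask the quenched share is 5.00%: protic impurity charged over free monomer charged. The same ratio gives 3.38%, 7.50% and 5.00% for those runs, each within a point of its gap.

| setting | north | north-east | south-west | flask |
|---|---|---|---|---|
| free monomer | 0.16 M | 0.16 M | 0.16 M | 0.16 M |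
| protic impurity | 5.4 mM | 12 mM | 8 mM | 8.00 mM |
| initiator | 1 mol% | 1 mol% | 2 mol% | 1 mol% |
| remark | run made earlier | run made earlier | run made earlier |  |
| time |  |  |  | 10 h |

| run | time / h | monomer in chains / % | free monomer / % |
|---|---|---|---|
| north | 1.50 | 3.1 | 94.4 |
| north | 3.00 | 5.1 | 89.9 |
| north | 5.00 | 10.2 | 85.9 |
| north | 6.00 | 12.5 | 84.5 |
| north | 8.00 | 12.2 | 81.1 |
| north-east | 0.667 | 0.5 | 93.7 |
| north-east | 1.33 | 1.8 | 90.5 |
| north-east | 2.50 | 4.5 | 89.0 |
| north-east | 4.00 | 8.6 | 84.3 |
| north-east | 8.00 | 14.1 | 78.9 |
| south-west | 0.667 | 1.2 | 93.7 |
| south-west | 2.00 | 9.3 | 87.4 |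
| south-west | 4.00 | 16.3 | 79.2 |
| south-west | 6.00 | 21.7 | 74.7 |
| south-west | 8.00 | 25.5 | 69.1 |

(readings scatter by 1 percentage point)

- the average divides the monomer in chains by the number of chains begun, living and dead together
- what was read earlier has a scatter of 1 percentage point, one standard deviation
- the earlier runs do not show the number of chains; that part of a forecast is a guess

1. average number of monomer units in a chain (chains begun, living or dead) at 10 h
2. part of the free monomer that has reacted at 10 h

When you come at 10 h, expect that share gone from the free monomer, plus what has gone into chains; at 8.00 h, north reads 12.2% in chains and north-east 14.1%. Leave the free monomer charge alone: the share is a ratio, so less monomer over the same impurity means a larger share.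

The forecast says 20.3% reacted and 15 units per chain, holding that “each impurity seems to consume one monomer quickly”.

The flask gives 20.4% and 15.4.

    free monomer + living end → monomer in chains + living end, rate k1*[living end]*[free monomer] (k = 22.0 M⁻¹ h⁻¹)
    living end → dead end (k = 0.160 h⁻¹)
    free monomer + initiator → living end + monomer in chains (k = 6.20 M⁻¹ h⁻¹)
    monomer in chains → over-reaction product (k = 3.30 × 10⁻⁵ h⁻¹)
    protic impurity + free monomer → quenched substrate (k = 15.0 M⁻¹ h⁻¹)

In this flask the quenched substrate at 10.0 h is 5.00%, matching the share of 5.00%, and it is a quarter of the 20.4% reacted, while 15.4% stands in chains. The neighbouring flask starts from 0.040 M of free monomer, with the protic impurity kept at 8.00 mM and the initiator at 1 mol% of the smaller charge, so its share is 20.0%, and its quenched substrate at 10.0 h is 19.9%. In that flask 23.1% of the free monomer reacts, yet its monomer in chains is 3.29% and its average chain is 3.78 units.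

All runs were computed for substances that don't exist, and the scatter is random.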